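The route rests on opening the tetralin ring of the cyclolignan half at C1–C8a and C2–C3. C1 is a diarylmethine and C3 a tertiary carbinol, both β to the carbon on C2, so with that carbon as an ester the ring is the product of a conjugate arylation and an aldol addition. With [RhCl(C2H4)2]2 and a chiral diene ligand, an arylboronate that carries an ortho 3-(benzyloxy)-2-oxopropyl chain adds to a bromocinnamate, and the rhodium enolate closes onto the ketone: both bonds and three stereocentres form in one operation. The all-cis oxolane half comes from a syn-aldol, a diazoketone O–H insertion and a face-selective epoxidation; a Suzuki coupling joins the halves.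

Key step: step 6

Remark on numbering: in the tetralin, C1 carries the pendant aryl group, C2 the ester or hydroxymethyl group, C3 the tertiary hydroxyl group, C4 is the benzylic CH2 and C8a is the ring-fusion carbon bonded to C1; in the oxolane, O1, C2 (aryl), C3 (CH2O group), C4 (carbinol), C5 (CH2).

Assumption: the (S,S) enantiomer of the chiral diene ligand is taken to deliver the aryl group to the Si face of the β-carbon of cinnamate 9; if the sense of induction is the opposite one, the (R,R) ligand is used instead.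

Step 1
Reactants: 1 1-(benzyloxy)-4-bromo-2-methoxybenzene; 2 benzyl glycidyl ether (racemic 2-[(benzyloxy)methyl]oxirane)
Product: 4 racemic 1-(benzyloxy)-3-[4-(benzyloxy)-3-methoxyphenyl]propan-2-ol, via aryllithium reagent 3 (not isolated)
Conditions: n-BuLi, THF, −78 °C; then 2, BF3·OEt2, −78 °C; aq. NH4Cl
Reagents that add atoms: none
Why: Bromine–lithium exchange gives the aryllithium, whose BF3-promoted opening of the terminal epoxide takes place at the unsubstituted carbon and should give the 1-arylpropan-2-ol; the carbinol centre is racemic and is removed in step 4.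

Step 2
Reactants: 4 racemic 1-(benzyloxy)-3-[4-(benzyloxy)-3-methoxyphenyl]propan-2-ol
Product: 5 racemic 1-(benzyloxy)-3-[4-(benzyloxy)-2-bromo-5-methoxyphenyl]propan-2-ol
Conditions: NBS, MeCN, 0 °C to rt
Reagents that add atoms: N-bromosuccinimide, O=C1CCC(=O)N1Br
Why: Electrophilic aromatic bromination of the dialkoxyarene should take place para to the methoxy group and ortho to the side chain, the most activated open position.

Step 3
Reactants: 5 racemic 1-(benzyloxy)-3-[4-(benzyloxy)-2-bromo-5-methoxyphenyl]propan-2-ol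
Product: 6 racemic 1-(benzyloxy)-3-[4-(benzyloxy)-5-methoxy-2-(4,4,5,5-tetramethyl-1,3,2-dioxaborolan-2-yl)phenyl]propan-2-ol
Conditions: Pd(dppf)Cl2 (5 mol%), B2pin2, KOAc, dioxane, 90 °C
Reagents that add atoms: bis(pinacolato)diboron, CC1(C)OB(OC1(C)C)B1OC(C)(C)C(C)(C)O1
Why: Miyaura borylation replaces the aryl bromide by the pinacol boronate under weakly basic conditions that the free secondary alcohol and the benzyl ethers tolerate.

Step 4
Reactants: 6 racemic 1-(benzyloxy)-3-[4-(benzyloxy)-5-methoxy-2-(4,4,5,5-tetramethyl-1,3,2-dioxaborolan-2-yl)phenyl]propan-2-ol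
Product: 7 1-(benzyloxy)-3-[4-(benzyloxy)-5-methoxy-2-(4,4,5,5-tetramethyl-1,3,2-dioxaborolan-2-yl)phenyl]propan-2-one
Conditions: Dess–Martin periodinane, CH2Cl2, 0 °C to rt
Reagents that add atoms: none
Why: Dess–Martin oxidation converts the secondary alcohol into the ketone under neutral conditions that leave the C–B bond intact.

Step 5
Reactants: 8 4-(benzyloxy)-3-bromo-5-methoxybenzaldehyde
Product: 9 methyl (E)-3-[4-(benzyloxy)-3-bromo-5-methoxyphenyl]prop-2-enoate
Conditions: Ph3P=CHCO2Me, toluene, 90 °C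
Reagents that add atoms: methyl (triphenylphosphoranylidene)acetate, COC(=O)C=P(c1ccccc1)(c1ccccc1)c1ccccc1
Why: Wittig olefination with the stabilised ylide should give the (E)-cinnamate selectively.

Step 6
Reactants: 7 1-(benzyloxy)-3-[4-(benzyloxy)-5-methoxy-2-(4,4,5,5-tetramethyl-1,3,2-dioxaborolan-2-yl)phenyl]propan-2-one; 9 methyl (E)-3-[4-(benzyloxy)-3-bromo-5-methoxyphenyl]prop-2-enoate
Product: 10 methyl (1S,2R,3S)-7-(benzyloxy)-1-[4-(benzyloxy)-3-bromo-5-methoxyphenyl]-3-[(benzyloxy)methyl]-3-hydroxy-6-methoxy-1,2,3,4-tetrahydronaphthalene-2-carboxylate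
Conditions: 7 (1.5 equiv), [RhCl(C2H4)2]2 (2.5 mol%), (S,S)-2,5-diphenylbicyclo[2.2.2]octa-2,5-diene (5.5 mol%), KOH (0.3 equiv), H2O (3 equiv), dioxane, 40 °C
Reagents that add atoms: none
Why: Transmetalation of 7 to the Rh(OH)(diene) species formed from [RhCl(C2H4)2]2, the ligand and KOH gives an arylrhodium species that adds across the cinnamate (aryl to the Si face of the β-carbon, the future C1), and the rhodium enolate so formed adds to the tethered α-benzyloxy ketone before it is protonated, so the C1–C8a and C2–C3 bonds form in one catalytic operation. The closest known reaction type is the rhodium-catalysed tandem conjugate arylation/aldol cyclisation of arylboron reagents with unsaturated carbonyl acceptors that carry a ketone, here run as a formal (4+2) annulation with the ketone on the aryl donor. The six-membered ring closes by a 6-(enolexo)-exo-trig aldol addition through a chair-like transition state. C1 (S) is set by the chiral diene ligand; C2 follows because the enolate reacts in the conformer of least allylic strain on the face that carries the tether, which places the ester trans to the C1 aryl group; C3 follows from the chair in which the benzyloxymethyl group is pseudo-equatorial and the metal-bound oxygen pseudo-axial, cis to the ester, and base-mediated reversibility of the aldol addition should favour the same isomer. The step needs C–B over C–Br chemoselectivity, which monovalent rhodium secures because it does not insert into the aryl bromide, and aldol closure faster than enolate protonation, which the low water content and the activated α-alkoxy ketone held six atoms away secure.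

Step 7
Reactants: 10 methyl (1S,2R,3S)-7-(benzyloxy)-1-[4-(benzyloxy)-3-bromo-5-methoxyphenyl]-3-[(benzyloxy)methyl]-3-hydroxy-6-methoxy-1,2,3,4-tetrahydronaphthalene-2-carboxylate
Product: 11 (2S,3S,4S)-6-(benzyloxy)-4-[4-(benzyloxy)-3-bromo-5-methoxyphenyl]-2-[(benzyloxy)methyl]-3-(hydroxymethyl)-7-methoxy-1,2,3,4-tetrahydronaphthalen-2-ol
Conditions: LiBH4, THF, MeOH (1 equiv), 0 °C to rt
Reagents that add atoms: none
Why: LiBH4 reduces the ester to the primary alcohol without touching the aryl bromide or the benzyl ethers, and removal of the β-hydroxy ester ends the risk of retro-aldol cleavage in the later basic steps.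

Step 8
Reactants: 11 (2S,3S,4S)-6-(benzyloxy)-4-[4-(benzyloxy)-3-bromo-5-methoxyphenyl]-2-[(benzyloxy)methyl]-3-(hydroxymethyl)-7-methoxy-1,2,3,4-tetrahydronaphthalen-2-ol
Product: 12 (2S,3S,4S)-6-(benzyloxy)-4-[4-(benzyloxy)-3-methoxy-5-(4,4,5,5-tetramethyl-1,3,2-dioxaborolan-2-yl)phenyl]-2-[(benzyloxy)methyl]-3-(hydroxymethyl)-7-methoxy-1,2,3,4-tetrahydronaphthalen-2-ol
Conditions: Pd(dppf)Cl2 (5 mol%), B2pin2, KOAc, dioxane, 90 °C
Reagents that add atoms: bis(pinacolato)diboron, CC1(C)OB(OC1(C)C)B1OC(C)(C)C(C)(C)O1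
Why: Miyaura borylation of the aryl bromide gives the coupling partner, and the free diol is tolerated under the weakly basic conditions.

Step 9
Reactants: 13 3-(benzyloxy)propanoic acid; 14 (R)-4-benzyloxazolidin-2-one
Product: 16 (R)-4-benzyl-3-[3-(benzyloxy)propanoyl]oxazolidin-2-one, via mixed pivalic anhydride 15 (not isolated)
Conditions: t-BuCOCl, Et3N, THF, −20 °C; then LiCl, 14, rt
Reagents that add atoms: none
Why: N-Acylation of the oxazolidinone through the mixed pivalic anhydride with LiCl activation is the standard way to load the chiral auxiliary.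

Step 10
Reactants: 16 (R)-4-benzyl-3-[3-(benzyloxy)propanoyl]oxazolidin-2-one; 8 4-(benzyloxy)-3-bromo-5-methoxybenzaldehyde
Product: 18 (R)-4-benzyl-3-[(2R,3R)-2-[(benzyloxy)methyl]-3-[4-(benzyloxy)-3-bromo-5-methoxyphenyl]-3-hydroxypropanoyl]oxazolidin-2-one, via boron enolate 17 (not isolated)
Conditions: Bu2BOTf, i-Pr2NEt, CH2Cl2, −78 to 0 °C; 8, −78 to 0 °C; pH 7 buffer, MeOH, H2O2
Reagents that add atoms: none
Why: Evans syn-aldol reaction: the (Z)-boron enolate reacts through a closed chair transition state on the face left open by the auxiliary benzyl group and should give the (2R,3R) syn adduct, which fixes the configurations of C2 and C3 of the oxolane.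

Step 11
Reactants: 18 (R)-4-benzyl-3-[(2R,3R)-2-[(benzyloxy)methyl]-3-[4-(benzyloxy)-3-bromo-5-methoxyphenyl]-3-hydroxypropanoyl]oxazolidin-2-one
Product: 19 (2R,3R)-2-[(benzyloxy)methyl]-3-[4-(benzyloxy)-3-bromo-5-methoxyphenyl]-3-hydroxypropanoic acid
Conditions: LiOH, H2O2, THF/H2O, 0 °C; Na2SO3; HCl to pH 3
Reagents that add atoms: lithium hydroperoxide (from LiOH and H2O2), [Li+].[O-]O
Why: Lithium hydroperoxide attacks the exocyclic imide carbonyl selectively and should release the acid and the auxiliary at 0 °C without epimerisation or retro-aldol cleavage.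

Step 12
Reactants: 19 (2R,3R)-2-[(benzyloxy)methyl]-3-[4-(benzyloxy)-3-bromo-5-methoxyphenyl]-3-hydroxypropanoic acid
Product: 21 (3R,4R)-3-[(benzyloxy)methyl]-4-[4-(benzyloxy)-3-bromo-5-methoxyphenyl]-1-diazo-4-hydroxybutan-2-one, via mixed carbonic anhydride 20 (not isolated)
Conditions: i-BuOCOCl, N-methylmorpholine, THF, −20 °C; CH2N2, Et2O, 0 °C to rt
Reagents that add atoms: diazomethane, C=[N+]=[N-]
Why: Acylation of diazomethane by the mixed carbonic anhydride (first stage of the Arndt–Eistert sequence) gives the diazoketone, the carboxylate being far more reactive toward the chloroformate than the hindered secondary alcohol.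

Step 13
Reactants: 21 (3R,4R)-3-[(benzyloxy)methyl]-4-[4-(benzyloxy)-3-bromo-5-methoxyphenyl]-1-diazo-4-hydroxybutan-2-one
Product: 22 (4R,5R)-4-[(benzyloxy)methyl]-5-[4-(benzyloxy)-3-bromo-5-methoxyphenyl]oxolan-3-one
Conditions: Rh2(OAc)4 (1 mol%), CH2Cl2, rt, slow addition
Reagents that add atoms: none
Why: Rhodium-carbenoid O–H insertion closes the five-membered ring under neutral conditions, so the cis relationship of the aryl and benzyloxymethyl groups, which follows from the syn-aldol once the former acyl carbon is a ring atom, is not epimerised.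

Step 14
Reactants: 22 (4R,5R)-4-[(benzyloxy)methyl]-5-[4-(benzyloxy)-3-bromo-5-methoxyphenyl]oxolan-3-one
Product: 23 (2R,3R)-2-[4-(benzyloxy)-3-bromo-5-methoxyphenyl]-3-[(benzyloxy)methyl]-4-methylideneoxolane
Conditions: Cp2TiMe2, toluene/THF, 65 °C, dark
Reagents that add atoms: dimethyltitanocene (Petasis reagent), C[Ti](C)(C1C=CC=C1)C1C=CC=C1
Why: Petasis methylenation is non-basic and should convert the epimerisable β-alkoxy ketone into the exocyclic alkene without epimerisation or β-elimination.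

Step 15
Reactants: 23 (2R,3R)-2-[4-(benzyloxy)-3-bromo-5-methoxyphenyl]-3-[(benzyloxy)methyl]-4-methylideneoxolane
Product: 24 (3R,6R,7R)-6-[4-(benzyloxy)-3-bromo-5-methoxyphenyl]-7-[(benzyloxy)methyl]-1,5-dioxaspiro[2.4]heptane (epoxide oxygen trans to both ring substituents)
Conditions: mCPBA, NaHCO3, CH2Cl2, 0 °C
Reagents that add atoms: 3-chloroperoxybenzoic acid, OOC(=O)c1cccc(Cl)c1
Why: Prilezhaev epoxidation should take place on the face of the exocyclic alkene opposite to the cis aryl and benzyloxymethyl groups, which sets the configuration of the future tertiary carbinol C4.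

Step 16
Reactants: 24 (3R,6R,7R)-6-[4-(benzyloxy)-3-bromo-5-methoxyphenyl]-7-[(benzyloxy)methyl]-1,5-dioxaspiro[2.4]heptane; 1 1-(benzyloxy)-4-bromo-2-methoxybenzene
Product: 26 (3S,4R,5R)-5-[4-(benzyloxy)-3-bromo-5-methoxyphenyl]-3-{[4-(benzyloxy)-3-methoxyphenyl]methyl}-4-[(benzyloxy)methyl]oxolan-3-ol, via aryl Grignard reagent 25 (not isolated)
Conditions: 1, Mg, THF, 40 °C; then CuI (15 mol%), 24, −40 to 0 °C; aq. NH4Cl
Reagents that add atoms: none
Why: Copper-catalysed Grignard opening of the 2,2-disubstituted epoxide at its CH2 carbon makes the benzylic CH2–aryl bond and leaves the C–O bond at the quaternary centre, and hence its configuration, untouched.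

Step 17
Reactants: 12 (2S,3S,4S)-6-(benzyloxy)-4-[4-(benzyloxy)-3-methoxy-5-(4,4,5,5-tetramethyl-1,3,2-dioxaborolan-2-yl)phenyl]-2-[(benzyloxy)methyl]-3-(hydroxymethyl)-7-methoxy-1,2,3,4-tetrahydronaphthalen-2-ol; 26 (3S,4R,5R)-5-[4-(benzyloxy)-3-bromo-5-methoxyphenyl]-3-{[4-(benzyloxy)-3-methoxyphenyl]methyl}-4-[(benzyloxy)methyl]oxolan-3-ol
Product: 27 hexa-O-benzyl ether of the target (benzyl on the four phenols, on the oxolane C3 hydroxymethyl group and on the hydroxymethyl group at the tetralin carbinol carbon C3)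
Conditions: Pd(OAc)2 (5 mol%), SPhos (10 mol%), K3PO4, toluene/H2O, 80 °C
Reagents that add atoms: none
Why: Suzuki–Miyaura coupling with a bulky biarylphosphine ligand suits the doubly ortho-oxygenated biaryl and tolerates the free hydroxyl groups.

Step 18
Reactants: 27 hexa-O-benzyl ether of the target
Product: 28 (2S,3S,4S)-4-{4-hydroxy-3-[2-hydroxy-5-{(2R,3R,4S)-4-hydroxy-4-[(4-hydroxy-3-methoxyphenyl)methyl]-3-(hydroxymethyl)oxolan-2-yl}-3-methoxyphenyl]-5-methoxyphenyl}-2,3-bis(hydroxymethyl)-7-methoxy-1,2,3,4-tetrahydronaphthalene-2,6-diol (CNP0344108.1)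
Conditions: H2 (1 atm), Pd/C (10 wt%), EtOAc/MeOH, rt
Reagents that add atoms: none
Why: Hydrogenolysis under neutral conditions should cleave the four aryl and two alkyl benzyl ethers and avoids the acid that would turn the 2-aryloxolane into an aryltetralin; the reaction is stopped once the benzyl ethers are gone so that the ring C–O bond of the oxolane is kept.

Compound list
1 | 1-(benzyloxy)-4-bromo-2-methoxybenzene | COc1cc(Br)ccc1OCc1ccccc1 | starting material
2 | benzyl glycidyl ether (racemic 2-[(benzyloxy)methyl]oxirane) | C(OCc1ccccc1)C1CO1 | starting material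
3 | [4-(benzyloxy)-3-methoxyphenyl]lithium | COc1cc([Li])ccc1OCc1ccccc1 | intermediate
4 | racemic 1-(benzyloxy)-3-[4-(benzyloxy)-3-methoxyphenyl]propan-2-ol | OC(Cc1ccc(OCc2ccccc2)c(OC)c1)COCc1ccccc1 | intermediate
5 | racemic 1-(benzyloxy)-3-[4-(benzyloxy)-2-bromo-5-methoxyphenyl]propan-2-ol | OC(Cc1cc(OC)c(OCc2ccccc2)cc1Br)COCc1ccccc1 | intermediate
6 | racemic 1-(benzyloxy)-3-[4-(benzyloxy)-5-methoxy-2-(4,4,5,5-tetramethyl-1,3,2-dioxaborolan-2-yl)phenyl]propan-2-ol | OC(Cc1cc(OC)c(OCc2ccccc2)cc1B1OC(C)(C)C(C)(C)O1)COCc1ccccc1 | intermediate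
7 | 1-(benzyloxy)-3-[4-(benzyloxy)-5-methoxy-2-(4,4,5,5-tetramethyl-1,3,2-dioxaborolan-2-yl)phenyl]propan-2-one | O=C(Cc1cc(OC)c(OCc2ccccc2)cc1B1OC(C)(C)C(C)(C)O1)COCc1ccccc1 | intermediate
8 | 4-(benzyloxy)-3-bromo-5-methoxybenzaldehyde | COc1cc(C=O)cc(Br)c1OCc1ccccc1 | starting material
9 | methyl (E)-3-[4-(benzyloxy)-3-bromo-5-methoxyphenyl]prop-2-enoate | COC(=O)/C=C/c1cc(OC)c(OCc2ccccc2)c(Br)c1 | intermediate
10 | methyl (1S,2R,3S)-7-(benzyloxy)-1-[4-(benzyloxy)-3-bromo-5-methoxyphenyl]-3-[(benzyloxy)methyl]-3-hydroxy-6-methoxy-1,2,3,4-tetrahydronaphthalene-2-carboxylate | COc1cc([C@H]2c3cc(OCc4ccccc4)c(OC)cc3C[C@@](O)(COCc3ccccc3)[C@@H]2C(=O)OC)cc(Br)c1OCc1ccccc1 | intermediate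
11 | (2S,3S,4S)-6-(benzyloxy)-4-[4-(benzyloxy)-3-bromo-5-methoxyphenyl]-2-[(benzyloxy)methyl]-3-(hydroxymethyl)-7-methoxy-1,2,3,4-tetrahydronaphthalen-2-ol | COc1cc([C@H]2c3cc(OCc4ccccc4)c(OC)cc3C[C@@](O)(COCc3ccccc3)[C@@H]2CO)cc(Br)c1OCc1ccccc1 | intermediate
12 | (2S,3S,4S)-6-(benzyloxy)-4-[4-(benzyloxy)-3-methoxy-5-(4,4,5,5-tetramethyl-1,3,2-dioxaborolan-2-yl)phenyl]-2-[(benzyloxy)methyl]-3-(hydroxymethyl)-7-methoxy-1,2,3,4-tetrahydronaphthalen-2-ol | COc1cc([C@H]2c3cc(OCc4ccccc4)c(OC)cc3C[C@@](O)(COCc3ccccc3)[C@@H]2CO)cc(B2OC(C)(C)C(C)(C)O2)c1OCc1ccccc1 | intermediate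
13 | 3-(benzyloxy)propanoic acid | OC(=O)CCOCc1ccccc1 | starting material
14 | (R)-4-benzyloxazolidin-2-one | O=C1N[C@H](Cc2ccccc2)CO1 | starting material
15 | 3-(benzyloxy)propanoic pivalic anhydride | CC(C)(C)C(=O)OC(=O)CCOCc1ccccc1 | intermediate
16 | (R)-4-benzyl-3-[3-(benzyloxy)propanoyl]oxazolidin-2-one | O=C(CCOCc1ccccc1)N1[C@H](Cc2ccccc2)COC1=O | intermediate
17 | (Z)-dibutylboron enolate of 16 | CCCCB(CCCC)O/C(=C\COCc1ccccc1)N1[C@H](Cc2ccccc2)COC1=O | intermediate
18 | (R)-4-benzyl-3-[(2R,3R)-2-[(benzyloxy)methyl]-3-[4-(benzyloxy)-3-bromo-5-methoxyphenyl]-3-hydroxypropanoyl]oxazolidin-2-one | O=C([C@H](COCc1ccccc1)[C@@H](O)c1cc(OC)c(OCc2ccccc2)c(Br)c1)N1[C@H](Cc2ccccc2)COC1=O | intermediate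
19 | (2R,3R)-2-[(benzyloxy)methyl]-3-[4-(benzyloxy)-3-bromo-5-methoxyphenyl]-3-hydroxypropanoic acid | OC(=O)[C@H](COCc1ccccc1)[C@@H](O)c1cc(OC)c(OCc2ccccc2)c(Br)c1 | intermediate
20 | isobutyl carbonic anhydride of acid 19 | CC(C)COC(=O)OC(=O)[C@H](COCc1ccccc1)[C@@H](O)c1cc(OC)c(OCc2ccccc2)c(Br)c1 | intermediate
21 | (3R,4R)-3-[(benzyloxy)methyl]-4-[4-(benzyloxy)-3-bromo-5-methoxyphenyl]-1-diazo-4-hydroxybutan-2-one | [N-]=[N+]=CC(=O)[C@H](COCc1ccccc1)[C@@H](O)c1cc(OC)c(OCc2ccccc2)c(Br)c1 | intermediate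
22 | (4R,5R)-4-[(benzyloxy)methyl]-5-[4-(benzyloxy)-3-bromo-5-methoxyphenyl]oxolan-3-one | O=C1CO[C@@H](c2cc(OC)c(OCc3ccccc3)c(Br)c2)[C@H]1COCc1ccccc1 | intermediate
23 | (2R,3R)-2-[4-(benzyloxy)-3-bromo-5-methoxyphenyl]-3-[(benzyloxy)methyl]-4-methylideneoxolane | C=C1CO[C@@H](c2cc(OC)c(OCc3ccccc3)c(Br)c2)[C@H]1COCc1ccccc1 | intermediate
24 | (3R,6R,7R)-6-[4-(benzyloxy)-3-bromo-5-methoxyphenyl]-7-[(benzyloxy)methyl]-1,5-dioxaspiro[2.4]heptane | C1[C@@]2(O1)CO[C@@H](c1cc(OC)c(OCc3ccccc3)c(Br)c1)[C@H]2COCc1ccccc1 | intermediate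
25 | [4-(benzyloxy)-3-methoxyphenyl]magnesium bromide | COc1cc([Mg]Br)ccc1OCc1ccccc1 | intermediate
26 | (3S,4R,5R)-5-[4-(benzyloxy)-3-bromo-5-methoxyphenyl]-3-{[4-(benzyloxy)-3-methoxyphenyl]methyl}-4-[(benzyloxy)methyl]oxolan-3-ol | COc1cc(C[C@@]2(O)CO[C@@H](c3cc(OC)c(OCc4ccccc4)c(Br)c3)[C@H]2COCc2ccccc2)ccc1OCc1ccccc1 | intermediate
27 | hexa-O-benzyl ether of the target: (2S,3S,4S)-6-(benzyloxy)-4-{4-(benzyloxy)-3-[2-(benzyloxy)-5-{(2R,3R,4S)-3-[(benzyloxy)methyl]-4-[4-(benzyloxy)-3-methoxybenzyl]-4-hydroxyoxolan-2-yl}-3-methoxyphenyl]-5-methoxyphenyl}-2-[(benzyloxy)methyl]-3-(hydroxymethyl)-7-methoxy-1,2,3,4-tetrahydronaphthalen-2-ol | COc1cc(C[C@@]2(O)CO[C@@H](c3cc(OC)c(OCc4ccccc4)c(-c4cc([C@H]5c6cc(OCc7ccccc7)c(OC)cc6C[C@@](O)(COCc6ccccc6)[C@@H]5CO)cc(OC)c4OCc4ccccc4)c3)[C@H]2COCc2ccccc2)ccc1OCc1ccccc1 | intermediate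
28 | CNP0344108.1: (2S,3S,4S)-4-{4-hydroxy-3-[2-hydroxy-5-{(2R,3R,4S)-4-hydroxy-4-[(4-hydroxy-3-methoxyphenyl)methyl]-3-(hydroxymethyl)oxolan-2-yl}-3-methoxyphenyl]-5-methoxyphenyl}-2,3-bis(hydroxymethyl)-7-methoxy-1,2,3,4-tetrahydronaphthalene-2,6-diol | COc1cc(C[C@@]2(O)CO[C@@H](c3cc(OC)c(O)c(-c4cc([C@H]5c6cc(O)c(OC)cc6C[C@@](O)(CO)[C@@H]5CO)cc(OC)c4O)c3)[C@H]2CO)ccc1O | target

Total step count: 18. Longest linear sequence: 10 steps (steps 9 to 18, from 13 and 14).

Steps most likely to fail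

Step 6. What may go wrong: protonation of the rhodium enolate before it reaches the ketone, protodeboronation of 7, or poor facial selectivity in the aldol closure. The fallback sets out from 26 and comes back to the route at 28. Treatment of 26 with CF3CO2H in CH2Cl2 at 0 °C should ionise the benzylic C–O bond of the oxolane and close the ring by Friedel–Crafts attack of the benzyl ring para to its methoxy group. This is the known acid-induced oxolane-to-aryltetralin rearrangement of this lignan class. It should give the isomeric tetralin bromide F1, with the two adjacent stereocentres of 26 unchanged and the aryl group in the favoured 1,2-trans position. Miyaura borylation as in step 8 gives the boronate F2. Suzuki coupling with a second portion of 26 as in step 17 gives the hexabenzyl ether F3, which differs from 27 only in which tetralin hydroxymethyl group carries the benzyl group. Hydrogenolysis as in step 18 then gives 28.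

Step 13. What may go wrong: capture of the rhodium carbenoid by the benzyl ether oxygen (oxonium ylide formation and benzyl shift) instead of the hydroxyl group, or decomposition of the unprotected hydroxy diazoketone. The fallback sets out from 18 and comes back at 22. Transamidation of 18 with AlMe3 and MeNH(OMe)·HCl gives the Weinreb amide F4. Addition of ClCH2Li (from ICH2Cl and MeLi·LiBr, THF, −78 °C) gives the chloromethyl ketone F5. Intramolecular Williamson etherification promoted by Ag2O then closes the oxolanone 22.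

Step 16. What may go wrong: halide-promoted rearrangement of the hindered spiro-epoxide to an aldehyde, or bromohydrin formation, outrunning attack at the neopentyl-type CH2 carbon. The fallback sets out from 22 and comes back at 26. Wittig olefination of 22 with the ylide from [4-(benzyloxy)-3-methoxybenzyl]triphenylphosphonium chloride (NaN(SiMe3)2, THF, −78 °C) gives the benzylidene oxolane F6 as an E/Z mixture, which is of no consequence. Epoxidation with mCPBA on the open face gives the aryl spiro-epoxide F7. LiAlH4 (THF, 0 °C) should then deliver hydride to the benzylic epoxide carbon and give 26.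

Further compounds
F1 | step 6 | (2S,3S,4S)-6-(benzyloxy)-4-[4-(benzyloxy)-3-bromo-5-methoxyphenyl]-3-[(benzyloxy)methyl]-2-(hydroxymethyl)-7-methoxy-1,2,3,4-tetrahydronaphthalen-2-ol | COc1cc([C@H]2c3cc(OCc4ccccc4)c(OC)cc3C[C@@](O)(CO)[C@@H]2COCc2ccccc2)cc(Br)c1OCc1ccccc1
F2 | step 6 | (2S,3S,4S)-6-(benzyloxy)-4-[4-(benzyloxy)-3-methoxy-5-(4,4,5,5-tetramethyl-1,3,2-dioxaborolan-2-yl)phenyl]-3-[(benzyloxy)methyl]-2-(hydroxymethyl)-7-methoxy-1,2,3,4-tetrahydronaphthalen-2-ol | COc1cc([C@H]2c3cc(OCc4ccccc4)c(OC)cc3C[C@@](O)(CO)[C@@H]2COCc2ccccc2)cc(B2OC(C)(C)C(C)(C)O2)c1OCc1ccccc1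
F3 | step 6 | hexa-O-benzyl ether of the target isomeric with 27 (free hydroxymethyl group on the tetralin carbinol carbon, benzyloxymethyl group on the neighbouring carbon) | COc1cc(C[C@@]2(O)CO[C@@H](c3cc(OC)c(OCc4ccccc4)c(-c4cc([C@H]5c6cc(OCc7ccccc7)c(OC)cc6C[C@@](O)(CO)[C@@H]5COCc5ccccc5)cc(OC)c4OCc4ccccc4)c3)[C@H]2COCc2ccccc2)ccc1OCc1ccccc1
F4 | step 13 | (2R,3R)-2-[(benzyloxy)methyl]-3-[4-(benzyloxy)-3-bromo-5-methoxyphenyl]-3-hydroxy-N-methoxy-N-methylpropanamide | CON(C)C(=O)[C@H](COCc1ccccc1)[C@@H](O)c1cc(OC)c(OCc2ccccc2)c(Br)c1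
F5 | step 13 | (3R,4R)-3-[(benzyloxy)methyl]-4-[4-(benzyloxy)-3-bromo-5-methoxyphenyl]-1-chloro-4-hydroxybutan-2-one | ClCC(=O)[C@H](COCc1ccccc1)[C@@H](O)c1cc(OC)c(OCc2ccccc2)c(Br)c1
F6 | step 16 | (2R,3R)-2-[4-(benzyloxy)-3-bromo-5-methoxyphenyl]-3-[(benzyloxy)methyl]-4-[4-(benzyloxy)-3-methoxybenzylidene]oxolane (E/Z mixture) | COc1cc(C=C2CO[C@@H](c3cc(OC)c(OCc4ccccc4)c(Br)c3)[C@H]2COCc2ccccc2)ccc1OCc1ccccc1
F7 | step 16 | (3S,6R,7R)-6-[4-(benzyloxy)-3-bromo-5-methoxyphenyl]-7-[(benzyloxy)methyl]-2-[4-(benzyloxy)-3-methoxyphenyl]-1,5-dioxaspiro[2.4]heptane (mixture at C2) | COc1cc(C2O[C@@]23CO[C@@H](c4cc(OC)c(OCc5ccccc5)c(Br)c4)[C@H]3COCc3ccccc3)ccc1OCc1ccccc1
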